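**Plan**
- Enabling feature: ring B (C5–C10) with its C8 methyl is the carvone ring (C9 = carbonyl carbon, C10 = α′-carbon, C5 = stereocentre). The isopropenyl group is C4 with C19 (its CH2) and C18 (its CH3), so ring A needs only C1–C3, hung on C10 as an acrylate, and one new bond, C3–C4.
- Cuts, last to first: butenolide O–C5′ and C4′–C5′ (ene-yne coupling/lactonisation), one-carbon alkyne homologation at C15, C13=C14 (Horner–Wadsworth–Emmons), C11–C12 (organoborane alkylation), C9=C11 (Wittig), C3–C4 (radical closure), C1–C10 and C20–C10 (enolate alkylations).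
- Forward order: carvone → C18 oxidised and masked as a dioxolane → C10 quaternised → hydrogen-atom-transfer radical closure of ring A → decarboxylation → side chain on C9 → 6α,8α-diol on ring B → (E)-enyne → (Z)-ylidene butenolide → acetal hydrolysis.
- Stereochemistry: C5 from (R)-carvone; C10 by alkylation anti to the C5 arm; C4 in the radical closure; C9 by α-face hydroboration; C8 by α-face enone epoxidation; C6 by thermodynamic metal–ammonia reduction; 13E from the olefination, exocyclic Z from the anti lactonisation.

Key step: step 6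

Remark: labdane-type numbering is used (ring A = C1–C5 + C10, ring B = C5–C10, C17 on C8, C18/C19 on C4, C20 on C10, chain C11–C16, butenolide C2′–C5′); the target is treated as the open 6α-hydroxy-18-aldehyde as drawn.
Remark: the C10 epimer mixture from step 4 and the C2 ester epimer from step 6 (drawn equatorial) are inconsequential, since both centres are re-formed or erased later.

Step 1
Reactants: 1 (R)-(−)-carvone
Product: 2 (R)-10-hydroxycarvone
Conditions: SeO2 (cat.), t-BuOOH, CH2Cl2, rt
Reagents that add atoms: tert-butyl hydroperoxide, CC(C)(C)OO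
Why: Riley-type allylic oxidation (ene reaction, then 2,3-shift) attacks only the electron-rich isopropenyl alkene and prefers its methyl over the ring methine, leaving the enone and the C5 stereocentre untouched; any enal formed by over-oxidation converges in step 2.

Step 2
Reactants: 2 (R)-10-hydroxycarvone
Product: 3 (R)-10-oxocarvone (2-substituted acrolein)
Conditions: TEMPO (cat.), PhI(OAc)2, CH2Cl2, rt
Reagents that add atoms: none
Why: Oxoammonium (TEMPO) oxidation of a primary allylic alcohol stops cleanly at the enal and does not touch the enone.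

Step 3
Reactants: 3 (R)-10-oxocarvone
Product: 4 (5R)-5-[1-(1,3-dioxolan-2-yl)ethenyl]-2-methylcyclohex-2-en-1-one
Conditions: Me3SiOCH2CH2OSiMe3, TMSOTf (cat.), CH2Cl2, −78 °C
Reagents that add atoms: 1,2-bis(trimethylsilyloxy)ethane, C[Si](C)(C)OCCO[Si](C)(C)C
Why: Silyl-triflate-catalysed acetalisation with the bis-silyl glycol is selective for the aldehyde over the conjugated ketone at low temperature and does not move the 1,1-disubstituted double bond; C18 is thereby fixed at the aldehyde oxidation level for the whole route.

Step 4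
Reactants: 4 dioxolane enone
Product: 5 6-methyl derivative of 4 (methyl mainly trans to the C5 arm)
Conditions: LiN(i-Pr)2, THF, −78 °C; MeI, −78 → −20 °C
Reagents that add atoms: iodomethane, CI
Why: Kinetic α′-deprotonation of the carvone-type enone followed by enolate alkylation installs the future C20 methyl; the configuration at this carbon is irrelevant because it is re-enolised in step 5.

Step 5
Reactants: 5 6-methyl enone; 6 methyl 2-(bromomethyl)acrylate
Product: 7 6-methyl-6-[2-(methoxycarbonyl)prop-2-enyl] enone (acrylate arm trans, methyl cis to the C5 arm)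
Conditions: LiN(i-Pr)2, THF, −78 °C; then 6, −78 → 0 °C
Reagents that add atoms: methyl 2-(bromomethyl)acrylate 6, C=C(CBr)C(=O)OC
Why: Alkylation of the tetrasubstituted lithium enolate by the reactive allylic bromide (direct or addition–elimination, same product) occurs on the face opposite the adjacent C5 substituent, which sets the C10 quaternary stereocentre with the two ring A arms trans.

Step 6
Reactants: 7 acrylate-armed enone
Product: 8 trans-fused 4α-(1,3-dioxolan-2-yl)-2α-methoxycarbonyl-4β,8,10β-trimethyl-5α-octal-7-en-9-one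
Conditions: Fe(acac)3 (cat.), PhSiH3, EtOH/ethylene glycol, 60 °C, degassed
Reagents that add atoms: none
Why: The iron hydride made from Fe(acac)3 and PhSiH3 gives a hydrogen atom to the CH2 terminus of the 1,1-disubstituted alkene (Markovnikov), producing the tertiary C4 radical that already carries the future C19 methyl and the masked C18 aldehyde; this nucleophilic radical adds to the unsubstituted acrylate terminus C3 and the α-ester radical is then reduced and protonated, so the step is an intramolecular metal-hydride hydrogen-atom-transfer Giese reaction (reductive olefin coupling). Ring A closes 6-endo-trig, the normal mode for a 5-hexenyl radical whose internal alkene carbon bears the ester, since 5-exo attack would hit the substituted, polarity-mismatched carbon. Because the two arms are trans on the cyclohexenone, only a trans-fused decalin can form. C4 is set in a chair-like transition state that places the branched dioxolanyl group equatorial (α) and the smaller methyl axial (β, syn to the C10 methyl); the branched acetal is expected to discriminate better than a CH2O substituent would. C2 is set on protonation and is expected as the equatorial ester, but it is erased in step 8. The step needs hydrogen-atom transfer to the isolated alkene in preference to the acrylate and the ring enone: the donor alkene is the most electron-rich and least hindered acceptor, and the trisubstituted enone lies where the C4 radical could only close a four-membered ring.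

Step 7
Reactants: 8 decalin ester
Product: 9 2α-carboxylic acid
Conditions: LiOH, THF/MeOH/H2O, rt; then 1 M HCl to pH 4, 0 °C
Reagents that add atoms: lithium hydroxide, [Li+].[OH-]
Why: Saponification of an unhindered secondary methyl ester; the dioxolane and the enone tolerate aqueous base and the brief cold acidification.

Step 8
Reactants: 9 carboxylic acid
Product: 11 4α-(1,3-dioxolan-2-yl)-4β,8,10β-trimethyl-5α-octal-7-en-9-one, via thiohydroxamate ester 10 (not isolated)
Conditions: N-hydroxypyridine-2-thione, DCC, DMAP (cat.), CH2Cl2, rt, dark; then t-BuSH, hν (tungsten lamp), rt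
Reagents that add atoms: none
Why: Barton reductive decarboxylation: the O-acyl thiohydroxamate fragments on irradiation to the secondary C2 radical, which takes hydrogen from the thiol faster than it can reach the remote enone, removing the activating group of the key step under neutral conditions.

Step 9
Reactants: 11 decalin enone
Product: 12 9-methylene compound (7,9(11)-diene)
Conditions: Ph3PCH3Br, KOt-Bu, toluene, 90 °C
Reagents that add atoms: methyltriphenylphosphonium bromide, C[P+](c1ccccc1)(c1ccccc1)c1ccccc1.[Br-]
Why: Wittig methylenation with the salt-free ylide at elevated temperature is the standard answer to hindered ketones flanked by a quaternary carbon; γ-enolisation is reversible and the acetal is inert.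

Step 10
Reactants: 12 diene
Product: 14 18,18-(ethylenedioxy)-14,15-dinorlabd-7-en-13-one, via B-alkyl-9-BBN 13 (not isolated)
Conditions: 9-BBN, THF, 0 → 65 °C; then bromoacetone, potassium 2,6-di-tert-butylphenoxide, THF, 0 °C → rt
Reagents that add atoms: bromoacetone, CC(=O)CBr
Why: 9-BBN hydroborates only the exocyclic 1,1-disubstituted alkene, boron going to C11 and hydrogen to C9 from the α-face, anti to the axial C10 methyl (9α-H, chain β and equatorial); the B-alkyl group then migrates from boron to the α-carbon of the bromoacetone enolate (organoborane α-alkylation of an α-bromo ketone under hindered phenoxide), which forms C11–C12 and gives the methyl ketone directly.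

Step 11
Reactants: 14 methyl ketone
Product: 15 13,13:18,18-bis(ethylenedioxy)-14,15-dinorlabd-7-ene
Conditions: Me3SiOCH2CH2OSiMe3, TMSOTf (cat.), CH2Cl2, −78 → −20 °C; pyridine
Reagents that add atoms: 1,2-bis(trimethylsilyloxy)ethane, C[Si](C)(C)OCCO[Si](C)(C)C
Why: Low-temperature silyl-triflate-catalysed ketalisation masks the side-chain ketone against the reducing step 14; any exchange at the C18 dioxolane is degenerate and the trisubstituted alkene does not migrate.

Step 12
Reactants: 15 bis-acetal alkene
Product: 16 13,13:18,18-bis(ethylenedioxy)-14,15-dinorlabd-7-en-6-one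
Conditions: CrO3, 3,5-dimethylpyrazole, CH2Cl2, −20 °C
Reagents that add atoms: chromium trioxide, O=[Cr](=O)=O
Why: Allylic oxidation by the hexavalent chromium–pyrazole complex converts the ring allylic methylene C6 into the conjugated ketone, as it does for drim-7-ene-type substrates; the hindered tertiary C9–H and the C17 methyl are not carried to a carbonyl, and acetals survive this reagent.

Step 13
Reactants: 16 7-en-6-one
Product: 17 7α,8α-epoxy-6-ketone
Conditions: 30% H2O2, NaOH, MeOH, 0 °C → rt
Reagents that add atoms: hydrogen peroxide, OO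
Why: Weitz–Scheffer nucleophilic epoxidation: hydroperoxide adds to C8 from the α-face, away from the axial C10 methyl and the β side chain on C9, so the C8–O bond is set α with the methyl β; the equatorial C9 chain and the trans ring fusion are the thermodynamic arrangements and are not at risk from the base.

Step 14
Reactants: 17 epoxy ketone
Product: 19 13,13:18,18-bis(ethylenedioxy)-14,15-dinorlabdane-6α,8α-diol, via 8α-hydroxy-6-ketone 18 (not isolated)
Conditions: Li, NH3(l)/THF, −78 °C; then EtOH, −78 → −33 °C; NH4Cl
Reagents that add atoms: none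
Why: Dissolving-metal reduction first cleaves the C7–O bond α to the ketone (retaining the 8α C–O bond) and, once the enolate is protonated, reduces the C6 ketone under thermodynamic control to the equatorial 6α-alcohol, the known outcome for cyclohexanones whose axial face is blocked by syn-axial methyl groups (here C17, C19, C20), where hydride reagents would give the axial epimer.

Step 15
Reactants: 19 diol bis-acetal
Product: 20 18,18-(ethylenedioxy)-6α,8α-dihydroxy-14,15-dinorlabdan-13-one
Conditions: PPTS, acetone/H2O, rt
Reagents that add atoms: water, O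
Why: Mild acid-catalysed transketalisation removes the dialkyl ketal, which ionises far more readily than the aldehyde-derived dioxolane on the quaternary C4, so C18 stays masked.

Step 16
Reactants: 20 dihydroxy methyl ketone
Product: 21 (13E)-18,18-(ethylenedioxy)-6α,8α-dihydroxy-N-methoxy-N-methyllabd-13-en-15-amide
Conditions: (EtO)2P(O)CH2C(O)N(OMe)Me, NaH, THF, 0 → 65 °C
Reagents that add atoms: diethyl (N-methoxy-N-methylcarbamoylmethyl)phosphonate, CCOP(=O)(CC(=O)N(C)OC)OCC
Why: Horner–Wadsworth–Emmons olefination of the methyl ketone, which is known to proceed on free 8α-hydroxy-13-ketones of this type, should favour the E trisubstituted alkene (larger chain trans to the carbonyl); the minor Z isomer is removed by chromatography.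

Step 17
Reactants: 21 unsaturated Weinreb amide
Product: 22 (13E)-18,18-(ethylenedioxy)-6α,8α-dihydroxylabd-13-en-15-al
Conditions: i-Bu2AlH, THF, −78 °C; aq. potassium sodium tartrate
Reagents that add atoms: none
Why: Hydride reduction of the N-methoxy-N-methylamide stops at the chelated hemiaminal, which releases the enal only on work-up; the acetal is stable to the aluminium hydride at −78 °C and the alkene geometry is untouched.

Step 18
Reactants: 22 (E)-enal
Product: 23 (13E)-enyne (C15≡C5′–H)
Conditions: Me3SiCHN2, LiN(i-Pr)2, THF, −78 °C → rt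
Reagents that add atoms: (trimethylsilyl)diazomethane, C[Si](C)(C)C=[N+]=[N-]
Why: Colvin homologation: 1,2-addition of lithiated trimethylsilyldiazomethane, Peterson-type loss of silanolate, loss of N2 and 1,2-hydrogen shift of the alkylidene carbene give the terminal alkyne with retention of the E alkene; excess base covers the two free hydroxyls, and the non-nucleophilic medium avoids conjugate addition to the enal.

Step 19
Reactants: 24 but-2-ynoic acid
Product: 25 (Z)-3-iodobut-2-enoic acid
Conditions: NaI, AcOH, 115 °C
Reagents that add atoms: sodium iodide, [Na+].[I-]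
Why: Anti hydroiodination of the ynoic acid (iodide at the β-carbon, proton delivered trans) gives the Z isomer with iodine cis to the carboxyl, as the lactonisation requires.

Step 20
Reactants: 23 (E)-enyne; 25 (Z)-3-iodobut-2-enoic acid
Product: 27 18,18-ethylene acetal of the target, via enynoic acid 26 (not isolated)
Conditions: Pd(PPh3)4 (cat.), CuI (cat.), Et3N, MeCN, rt, dark
Reagents that add atoms: (Z)-3-iodobut-2-enoic acid 25, C/C(I)=C/C(=O)O
Why: Sonogashira coupling (oxidative addition of the vinyl iodide to zerovalent palladium, copper acetylide transfer) gives the (Z)-en-4-ynoic acid, whose carboxylate adds 5-exo-dig and anti across the alkyne to form the 4-methyl-5-ylidene butenolide with Z exocyclic geometry; free hydroxyls and the acetal are spectators.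

Step 21
Reactants: 27 acetal-protected target
Product: 28 CNP0278517.1
Conditions: 1 M HCl, THF, rt, dark
Reagents that add atoms: water, O
Why: Acid-catalysed acetal hydrolysis releases the non-enolisable C18 aldehyde as the last step; dilute acid at room temperature is expected to leave the tertiary C8 alcohol and the dienyl butenolide intact.

**Compound list**
1 | (R)-(−)-carvone | CC1=CC[C@@H](C(C)=C)CC1=O | starting material
2 | (R)-10-hydroxycarvone, (5R)-5-(3-hydroxyprop-1-en-2-yl)-2-methylcyclohex-2-en-1-one | CC1=CC[C@@H](C(=C)CO)CC1=O | intermediate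
3 | (R)-10-oxocarvone, 2-[(1R)-4-methyl-5-oxocyclohex-3-en-1-yl]prop-2-enal | CC1=CC[C@@H](C(=C)C=O)CC1=O | intermediate
4 | (5R)-5-[1-(1,3-dioxolan-2-yl)ethenyl]-2-methylcyclohex-2-en-1-one | CC1=CC[C@@H](C(=C)C2OCCO2)CC1=O | intermediate
5 | 6-methyl derivative of 4, methyl trans to the C5 arm (major epimer) | O=C1C(C)=CC[C@@H](C(=C)C2OCCO2)[C@@H]1C | intermediate
6 | methyl 2-(bromomethyl)acrylate | C=C(CBr)C(=O)OC | starting material
7 | 6-methyl-6-[2-(methoxycarbonyl)prop-2-enyl] derivative of 4, methyl cis and acrylate arm trans to the C5 arm | O=C1C(C)=CC[C@@H](C(=C)C2OCCO2)[C@]1(C)CC(=C)C(=O)OC | intermediate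
8 | trans-fused 4α-(1,3-dioxolan-2-yl)-2α-methoxycarbonyl-4β,8,10β-trimethyl-5α-octal-7-en-9-one | O=C1[C@@]2(C)C[C@@H](C(=O)OC)C[C@@](C)(C3OCCO3)[C@@H]2CC=C1C | intermediate
9 | 2α-carboxylic acid corresponding to 8 | O=C1[C@@]2(C)C[C@@H](C(=O)O)C[C@@](C)(C3OCCO3)[C@@H]2CC=C1C | intermediate
10 | O-acyl thiohydroxamate (2-thioxopyridin-1-yl ester) of 9 | O=C1[C@@]2(C)C[C@@H](C(=O)ON3C=CC=CC3=S)C[C@@](C)(C4OCCO4)[C@@H]2CC=C1C | intermediate
11 | 4α-(1,3-dioxolan-2-yl)-4β,8,10β-trimethyl-5α-octal-7-en-9-one | O=C1[C@@]2(C)CCC[C@@](C)(C3OCCO3)[C@@H]2CC=C1C | intermediate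
12 | 9-methylene analogue of 11 (7,9(11)-diene) | C=C1[C@@]2(C)CCC[C@@](C)(C3OCCO3)[C@@H]2CC=C1C | intermediate
13 | B-alkyl-9-BBN, boron on C11, 9α-H | C(B1C2CCCC1CCC2)[C@@H]3[C@@]4(C)CCC[C@@](C)(C5OCCO5)[C@@H]4CC=C3C | intermediate
14 | 18,18-(ethylenedioxy)-14,15-dinorlabd-7-en-13-one | CC(=O)CC[C@@H]1[C@@]2(C)CCC[C@@](C)(C3OCCO3)[C@@H]2CC=C1C | intermediate
15 | 13,13:18,18-bis(ethylenedioxy)-14,15-dinorlabd-7-ene | CC1(CC[C@@H]2[C@@]3(C)CCC[C@@](C)(C4OCCO4)[C@@H]3CC=C2C)OCCO1 | intermediate
16 | 13,13:18,18-bis(ethylenedioxy)-14,15-dinorlabd-7-en-6-one | CC1(CC[C@@H]2[C@@]3(C)CCC[C@@](C)(C4OCCO4)[C@@H]3C(=O)C=C2C)OCCO1 | intermediate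
17 | 7α,8α-epoxy-13,13:18,18-bis(ethylenedioxy)-14,15-dinorlabdan-6-one | CC1(CC[C@@H]2[C@@]3(C)CCC[C@@](C)(C4OCCO4)[C@@H]3C(=O)[C@@H]5[C@@]2(C)O5)OCCO1 | intermediate
18 | 8α-hydroxy-13,13:18,18-bis(ethylenedioxy)-14,15-dinorlabdan-6-one | CC1(CC[C@@H]2[C@@]3(C)CCC[C@@](C)(C4OCCO4)[C@@H]3C(=O)C[C@@]2(C)O)OCCO1 | intermediate
19 | 13,13:18,18-bis(ethylenedioxy)-14,15-dinorlabdane-6α,8α-diol | CC1(CC[C@@H]2[C@@]3(C)CCC[C@@](C)(C4OCCO4)[C@@H]3[C@@H](O)C[C@@]2(C)O)OCCO1 | intermediate
20 | 18,18-(ethylenedioxy)-6α,8α-dihydroxy-14,15-dinorlabdan-13-one | CC(=O)CC[C@@H]1[C@@]2(C)CCC[C@@](C)(C3OCCO3)[C@@H]2[C@@H](O)C[C@@]1(C)O | intermediate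
21 | (13E)-18,18-(ethylenedioxy)-6α,8α-dihydroxy-N-methoxy-N-methyllabd-13-en-15-amide | CON(C)C(=O)/C=C(\C)CC[C@@H]1[C@@]2(C)CCC[C@@](C)(C3OCCO3)[C@@H]2[C@@H](O)C[C@@]1(C)O | intermediate
22 | (13E)-18,18-(ethylenedioxy)-6α,8α-dihydroxylabd-13-en-15-al | O=C/C=C(\C)CC[C@@H]1[C@@]2(C)CCC[C@@](C)(C3OCCO3)[C@@H]2[C@@H](O)C[C@@]1(C)O | intermediate
23 | (13E)-enyne, the C15 aldehyde of 22 converted into C15≡C5′–H | C#C/C=C(\C)CC[C@@H]1[C@@]2(C)CCC[C@@](C)(C3OCCO3)[C@@H]2[C@@H](O)C[C@@]1(C)O | intermediate
24 | but-2-ynoic acid | CC#CC(=O)O | starting material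
25 | (Z)-3-iodobut-2-enoic acid | C/C(I)=C/C(=O)O | intermediate
26 | (2Z,6E)-3,7-dimethyl-2,6-dien-4-ynoic acid carrying the bicyclic diol on C9 (coupling product before lactonisation) | OC(=O)/C=C(/C)C#C/C=C(\C)CC[C@@H]1[C@@]2(C)CCC[C@@](C)(C3OCCO3)[C@@H]2[C@@H](O)C[C@@]1(C)O | intermediate
27 | 18,18-ethylene acetal of the target | CC1=CC(=O)O/C1=C\C=C(/C)CC[C@@H]1[C@@]2(C)CCC[C@@](C)(C3OCCO3)[C@@H]2[C@@H](O)C[C@@]1(C)O | intermediate
28 | CNP0278517.1 | CC1=CC(=O)O/C1=C\C=C(/C)CC[C@@H]1[C@@]2(C)CCC[C@@](C)(C=O)[C@@H]2[C@@H](O)C[C@@]1(C)O | target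

**Step count**
Total: 21 steps. Longest linear sequence: 20 steps (steps 1–18, 20, 21); step 19 is a one-step side branch.

**Steps most likely to fail**

Step 6. Hydrogen-atom transfer may go to the acrylate instead of the isolated alkene, the C4 radical may be reduced before it cyclises, or facial discrimination at C4 may be weak. The fallback generates the same C4 radical site-specifically from an epoxide with trivalent titanium and closes the same C3–C4 bond. It sets out from carvone 1. Kinetic methylation (LiN(i-Pr)2, MeI) should give trans-6-methylcarvone F1, and alkylation with 6 under the conditions of step 5 the acrylate-armed 6-methylcarvone F2. mCPBA epoxidises only the isopropenyl group to the 8,9-epoxide F3 (both oxirane epimers serve). Cp2TiCl (from Cp2TiCl2 and Zn, THF) opens the epoxide to the β-titanoxy tertiary radical, which cannot form anywhere else and closes 6-endo onto the acrylate with the bulky CH2O–Ti arm equatorial, giving the 18-hydroxy decalin ester F4. Dess–Martin oxidation then gives the 18-aldehyde F5, and acetalisation as in step 3 returns to the route at 8.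

Step 10. Transfer of the hindered, β-branched alkyl group from boron to the bromoacetone enolate may be slower than protonolysis or migration of a ring B–C bond. The fallback keeps the hydroboration and builds the ketone by carbonyl chemistry. It sets out from 12. 9-BBN followed by NaOH/H2O2 should give the 11-hydroxy compound F6 (drimenol type), and buffered Dess–Martin oxidation the 11-aldehyde F7. Wittig reaction with the neutral stabilised ylide Ph3P=CHC(O)CH3 gives the (E)-enone F8 without enolising C9. Conjugate reduction with [(Ph3P)CuH]6, which leaves the trisubstituted ring alkene alone, returns to the route at 14.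

Step 14. The β-alkoxy ketone formed on epoxide cleavage may undergo retro-aldol ring opening before the carbonyl is reduced, or protonation may not fully follow thermodynamic control at C6. The fallback avoids the C6 ketone altogether and delivers both oxygens from the α-face. It sets out from 15. mCPBA should give the 7α,8α-epoxide F9. (PhSe)2/NaBH4 opens it at the secondary carbon to the 7β-phenylseleno-8α-ol F10, and H2O2 then effects selenoxide syn-elimination, possible only toward C6, to the 8α-hydroxy-6-ene F11. VO(acac)2/t-BuOOH epoxidises syn to the tertiary hydroxyl to the 6α,7α-epoxy-8α-ol F12. NaAlH2(OCH2CH2OMe)2 then delivers hydride to C7 of the 2,3-epoxy alcohol (1,3-diol-selective opening, with the alternative C6 trajectory blocked by three syn-axial methyls) and returns to the route at 19.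

**Further compounds**
F1 | step 6 | trans-6-methylcarvone | O=C1C(C)=CC[C@@H](C(C)=C)[C@@H]1C
F2 | step 6 | 6-methyl-6-[2-(methoxycarbonyl)prop-2-enyl]carvone, acrylate arm trans to isopropenyl | O=C1C(C)=CC[C@@H](C(C)=C)[C@]1(C)CC(=C)C(=O)OC
F3 | step 6 | 8,9-epoxide of F2, epimers at the oxirane carbon | O=C1C(C)=CC[C@@H](C2(C)CO2)[C@]1(C)CC(=C)C(=O)OC
F4 | step 6 | 4α-hydroxymethyl analogue of 8 (18-alcohol) | O=C1[C@@]2(C)C[C@@H](C(=O)OC)C[C@@](C)(CO)[C@@H]2CC=C1C
F5 | step 6 | 4α-formyl analogue of 8 (18-aldehyde) | O=C1[C@@]2(C)C[C@@H](C(=O)OC)C[C@@](C)(C=O)[C@@H]2CC=C1C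
F6 | step 10 | 11-hydroxy compound, 9β-CH2OH on the 7-ene | OC[C@@H]1[C@@]2(C)CCC[C@@](C)(C3OCCO3)[C@@H]2CC=C1C
F7 | step 10 | 11-aldehyde, 9β-CHO on the 7-ene | O=C[C@@H]1[C@@]2(C)CCC[C@@](C)(C3OCCO3)[C@@H]2CC=C1C
F8 | step 10 | (E)-enone, 18,18-(ethylenedioxy)-14,15-dinorlabda-7,11-dien-13-one | CC(=O)/C=C/[C@@H]1[C@@]2(C)CCC[C@@](C)(C3OCCO3)[C@@H]2CC=C1C
F9 | step 14 | 7α,8α-epoxide of 15 | CC1(CC[C@@H]2[C@@]3(C)CCC[C@@](C)(C4OCCO4)[C@@H]3C[C@@H]5[C@@]2(C)O5)OCCO1
F10 | step 14 | 7β-phenylseleno-8α-ol | CC1(CC[C@@H]2[C@@]3(C)CCC[C@@](C)(C4OCCO4)[C@@H]3C[C@H]([Se]c5ccccc5)[C@@]2(C)O)OCCO1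
F11 | step 14 | 8α-hydroxy-6-ene | CC1(CC[C@@H]2[C@@]3(C)CCC[C@@](C)(C4OCCO4)[C@@H]3C=C[C@@]2(C)O)OCCO1
F12 | step 14 | 6α,7α-epoxy-8α-ol | CC1(CC[C@@H]2[C@@]3(C)CCC[C@@](C)(C4OCCO4)[C@@H]3[C@@H]5[C@@H](O5)[C@@]2(C)O)OCCO1
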